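**Retrosynthetic overview**

1. Target 34 ⇐ C15 desilylation ⇐ C8 angeloylation ⇐ ring A (O–C10–C1–C2=C3–C4–C5) opened at C2=C3 by ring-closing metathesis of a C1 vinyl ketone with a C4 vinyl group. One double Mannich methylenation supplies both the lactone methylene C13 and the vinyl ketone carbon; the C1 acetyl comes from hydration of a C10 ethynyl group.
2. Ring B (oxepane O–C10–C9–C8–C7–C6–C5) holds the feature the plan rests on: quaternary C10 is bonded to the ring oxygen and C8, two carbons on, is oxygenated. This 1,3-O/O (aldol) pattern is cut at C9–C10 into a ketone-derived oxocarbenium ion at C10 (mixed methyl ketal on O5, from 4-(trimethylsilyl)but-3-yn-2-one) and the enol silane of a C8 methyl ketone.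
3. The C6/C7 trans γ-lactone is in place before that step, from (S)-5-(hydroxymethyl)furan-2(5H)-one by trans cuprate addition of the C8–C9 unit. It tells O6 from O5 without protecting groups and, being trans, keeps the C5 hydroxyl from forming a five-membered hemiketal with the C8 ketone.
4. C4 and C5 are set by Felkin-controlled addition of a (Z)-γ-(silyloxymethyl)allylsilane, from (Z)-but-2-ene-1,4-diol, to the C5 aldehyde. C3 is carried as the resulting vinyl group and C15 as a TBDPS ether.
5. Ring order: lactone (from the starting material) → ring B (step 13) → ring A (step 20).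

Key step: step 13

Remark on the chemistry: read as written, the SMILES places C1 and C4 on opposite faces of ring B (5R,10S), that is, a trans-intrabridgehead (in,out) 11-oxabicyclo[4.4.1]undecenone; the route is built for exactly this configuration. Germacrane numbering (C1–C15) of the target is used for all intermediates.

**Route**

Step 1
Reactants: 1 (S)-5-(hydroxymethyl)furan-2(5H)-one
Product: 2 (S)-5-{[(tert-butyldimethylsilyl)oxy]methyl}furan-2(5H)-one
Conditions: TBSCl, imidazole, CH2Cl2, 0 °C → rt
Reagents that add atoms: tert-butyldimethylsilyl chloride, CC(C)(C)[Si](C)(C)Cl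
Why: Routine silylation of the primary alcohol; the C6 stereocentre of the chiral-pool butenolide is untouched.

Step 2
Reactants: 2 (S)-5-{[(tert-butyldimethylsilyl)oxy]methyl}furan-2(5H)-one; 3 isopropenylmagnesium bromide
Product: 4 (4R,5S)-5-{[(tert-butyldimethylsilyl)oxy]methyl}-4-(prop-1-en-2-yl)dihydrofuran-2(3H)-one
Conditions: CuBr·SMe2 (10 mol%), THF, −78 → −40 °C; aq. NH4Cl
Reagents that add atoms: none
Why: Copper-catalysed conjugate addition of the Grignard reagent to the butenolide, in which the nucleophile should add anti to the C6 silyloxymethyl group and so set C7 with the C8 unit trans to C5 on the lactone.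

Step 3
Reactants: 4 (4R,5S)-5-{[(tert-butyldimethylsilyl)oxy]methyl}-4-(prop-1-en-2-yl)dihydrofuran-2(3H)-one
Product: 6 (4S,5S)-4-acetyl-5-{[(tert-butyldimethylsilyl)oxy]methyl}dihydrofuran-2(3H)-one, via secondary ozonide 5 (not isolated)
Conditions: O3, CH2Cl2, −78 °C; then Me2S, −78 °C → rt
Reagents that add atoms: ozone, [O-][O+]=O
Why: Ozonolysis of the 1,1-disubstituted alkene with reductive work-up should give the C8 methyl ketone (C9 = methyl), and any epimerisation at C7 can only return the more stable trans lactone.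

Step 4
Reactants: 6 (4S,5S)-4-acetyl-5-{[(tert-butyldimethylsilyl)oxy]methyl}dihydrofuran-2(3H)-one
Product: 7 (4S,5S)-4-acetyl-5-(hydroxymethyl)dihydrofuran-2(3H)-one
Conditions: aq. HF (48%), MeCN, 0 °C
Reagents that add atoms: none
Why: Acidic fluoride cleavage of the primary silyl ether avoids base, which could eliminate the lactone oxygen β to the C8 ketone.

Step 5
Reactants: 7 (4S,5S)-4-acetyl-5-(hydroxymethyl)dihydrofuran-2(3H)-one
Product: 8 (2S,3S)-3-acetyl-5-oxotetrahydrofuran-2-carbaldehyde
Conditions: Dess–Martin periodinane, NaHCO3, CH2Cl2, 0 °C → rt; used crude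
Reagents that add atoms: none
Why: Buffered Dess–Martin oxidation should give the C5 aldehyde without epimerising C6, and the trans arrangement on the lactone rules out an intramolecular aldol with the C8 ketone.

Step 6
Reactants: 9 (Z)-but-2-ene-1,4-diol
Product: 10 (Z)-4-[(tert-butyldiphenylsilyl)oxy]but-2-en-1-ol
Conditions: NaH (1.0 equiv), THF, 0 °C; then TBDPSCl (1.0 equiv)
Reagents that add atoms: tert-butyldiphenylsilyl chloride, CC(C)(C)[Si](Cl)(c1ccccc1)c1ccccc1
Why: Monosilylation of the symmetric diol through its sparingly soluble monosodium alkoxide, a standard desymmetrisation.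

Step 7
Reactants: 10 (Z)-4-[(tert-butyldiphenylsilyl)oxy]but-2-en-1-ol
Product: 11 (Z)-tert-butyl[(4-chlorobut-2-en-1-yl)oxy]diphenylsilane
Conditions: MsCl, 2,4,6-collidine, LiCl, DMF, 0 °C
Reagents that add atoms: lithium chloride, [Li+].[Cl-]
Why: In situ mesylation and SN2 displacement by chloride converts the allylic alcohol into the chloride without allylic transposition or loss of the Z geometry.

Step 8
Reactants: 8 (2S,3S)-3-acetyl-5-oxotetrahydrofuran-2-carbaldehyde; 11 (Z)-tert-butyl[(4-chlorobut-2-en-1-yl)oxy]diphenylsilane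
Product: 13 (4S,5S)-4-acetyl-5-[(1R,2R)-2-{[(tert-butyldiphenylsilyl)oxy]methyl}-1-hydroxybut-3-en-1-yl]dihydrofuran-2(3H)-one, via (Z)-allyltrichlorosilane 12 (not isolated)
Conditions: 11, HSiCl3, CuCl (5 mol%), i-Pr2NEt, Et2O, rt, volatiles removed; then 8, DMF, 0 °C; aq. NaHCO3
Reagents that add atoms: none
Why: DMF-promoted allylation of the aldehyde by the allyltrichlorosilane through a closed chair transition state, in which the Z olefin should give the 4,5-syn relation and Felkin–Anh attack anti to the C6–O bond the 5,6-anti relation (4R,5R), while the C8 ketone does not react.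

Step 9
Reactants: 14 4-(trimethylsilyl)but-3-yn-2-one
Product: 15 (3,3-dimethoxybut-1-yn-1-yl)trimethylsilane
Conditions: HC(OMe)3, MeOH, TsOH·H2O (cat.), rt
Reagents that add atoms: trimethyl orthoformate, COC(OC)OC
Why: Acid-catalysed ketalisation of the ynone, driven by the orthoformate as water scavenger.

Step 10
Reactants: 15 (3,3-dimethoxybut-1-yn-1-yl)trimethylsilane
Product: 16 (3-methoxybut-3-en-1-yn-1-yl)trimethylsilane
Conditions: TMSOTf, i-Pr2NEt, CH2Cl2, −20 °C → rt
Reagents that add atoms: none
Why: Silyl triflate/amine-mediated elimination of methanol from a dimethyl ketal is a standard route to the methyl enol ether, here the 2-methoxy enyne.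

Step 11
Reactants: 13 (4S,5S)-4-acetyl-5-[(1R,2R)-2-{[(tert-butyldiphenylsilyl)oxy]methyl}-1-hydroxybut-3-en-1-yl]dihydrofuran-2(3H)-one; 16 (3-methoxybut-3-en-1-yn-1-yl)trimethylsilane
Product: 17 O5 mixed methyl ketal of 13 with 4-(trimethylsilyl)but-3-yn-2-one (both epimers at the ketal carbon)
Conditions: 16 (3 equiv), PPTS (5 mol%), 4 Å MS, CH2Cl2, 0 °C → rt; Et3N quench
Reagents that add atoms: none
Why: Acid-catalysed Markovnikov addition of the free C5 hydroxyl to the enol ether (as in 2-methoxypropene protection) should give the mixed ketal, and both ketal epimers converge in step 13.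

Step 12
Reactants: 17 O5 mixed methyl ketal
Product: 18 C8 trimethylsilyl enol ether of 17 (key-step precursor)
Conditions: LiN(i-Pr)2, TMSCl (in situ quench), THF, −78 °C; non-aqueous work-up
Reagents that add atoms: chlorotrimethylsilane, C[Si](C)(C)Cl
Why: Kinetic deprotonation of the methyl ketone at the unhindered C9 methyl with immediate silylation should give the terminal enol silane and avoid the C7 enolate, which could expel the lactone oxygen.

Step 13
Reactants: 18 C8 trimethylsilyl enol ether of the mixed ketal
Product: 20 ring B oxepan-4-one (5,10-epoxy-8-oxo-6,12-olide bearing 10-methyl and 10-[(trimethylsilyl)ethynyl]; 4R,5R,6S,7S,10S), via C10 oxocarbenium triflate 19 (not isolated)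
Conditions: TMSOTf (0.3 equiv), 2,6-di-tert-butyl-4-methylpyridine (0.5 equiv), CH2Cl2, −78 °C; Et3N, then aq. NaHCO3
Reagents that add atoms: none
Why: Proposed new method: TMSOTf silylates the less hindered methoxy oxygen of the mixed ketal, methoxytrimethylsilane leaves, and the propargyl-stabilised oxocarbenium ion 19 (C10=O5+) is attacked at C10 by C9 of the C8 enol silane, after which loss of the silyl group returns TMSOTf and the C8 ketone; the closest known reaction types are the Petasis–Ferrier rearrangement and intramolecular Mukaiyama aldol additions to acetals, both established for tetrahydropyran-4-ones but not for a ketone-derived oxocarbenium ion closing an oxepan-4-one. Ring B (O–C10–C9–C8–C7–C6–C5) closes in a seven-membered mode with both the enol C8=C9 bond and the C10=O+ bond inside the new ring (7-enolendo-endo), helped by the trans lactone, which holds C5 and C8 within reach. The new stereocentre C10 is set by the oxocarbenium geometry and a chair-like transition state: the C5 substituent sits syn to the rod-like alkyne, the C4 side chain and the lactone bonds are pseudo-equatorial, so the methyl group should end pseudo-equatorial and cis to C4 and the alkynyl group pseudo-axial and trans to C4 (10S). The step needs ionisation of C10–OMe and not C10–O5 (the methoxy oxygen is the more accessible), C-attack by the enol silane and not Prins attack by the C3 vinyl group (a monosubstituted alkene is many orders of magnitude less nucleophilic), and no participation by O15 (hindered TBDPS ether); the pyridine base scavenges triflic acid so that neither enol silane nor ketal is protonated.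

Step 14
Reactants: 20 ring B oxepan-4-one
Product: 21 8β-alcohol (4R,5R,6S,7R,8R,10S)
Conditions: LiBH(s-Bu)3 (L-Selectride), THF, −78 °C; AcOH quench
Reagents that add atoms: none
Why: The bulky hydride should attack the ring B ketone from the peripheral direction on the side of the pseudo-axial H7, as in reductions of 2-alkylcycloalkanones, to give the alcohol cis to C11 (8R), while the lactone is inert at −78 °C and the acidic quench avoids translactonisation.

Step 15
Reactants: 21 8β-alcohol
Product: 22 C8 triethylsilyl ether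
Conditions: TESOTf, 2,6-lutidine, CH2Cl2, −78 → 0 °C
Reagents that add atoms: triethylsilyl trifluoromethanesulfonate, CC[Si](CC)(CC)OS(=O)(=O)C(F)(F)F
Why: Silylation of the hindered secondary alcohol blocks translactonisation to C8 and protects O8 against the strong base of step 18, with a group that can later be removed in the presence of the TBDPS ether.

Step 16
Reactants: 22 C8 triethylsilyl ether
Product: 23 terminal alkyne (10-ethynyl)
Conditions: K2CO3 (cat.), MeOH, 0 °C
Reagents that add atoms: none
Why: Methanolysis of the alkynyl C–Si bond is fast under mild carbonate catalysis, which the TES and TBDPS ethers and the lactone should tolerate at 0 °C.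

Step 17
Reactants: 23 terminal alkyne
Product: 24 C1 methyl ketone (10-acetyl)
Conditions: (Ph3P)AuNTf2 (3 mol%), 1,4-dioxane/H2O (10:1), 50 °C
Reagents that add atoms: water, O
Why: Gold-catalysed Markovnikov hydration of the terminal alkyne should give the C1 methyl ketone (C2 = methyl) under near-neutral conditions that leave the vinyl group and silyl ethers alone.

Step 18
Reactants: 24 C1 methyl ketone
Product: 26 bis-Mannich base (C11–CH2NMe2 and C2–CH2NMe2), via dilithium bis-enolate 25 (not isolated)
Conditions: LiN(i-Pr)2 (2.4 equiv), THF, −78 °C; then CH2=NMe2+ I− (3 equiv), −78 → 0 °C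
Reagents that add atoms: dimethylmethylideneammonium iodide (Eschenmoser's salt), C=[N+](C)C.[I-]
Why: The ketone can enolise only towards its methyl group (C10 is quaternary) and the lactone only at C11, so the bis-enolate should be aminomethylated at exactly the two carbons that need a methylene (Mannich reaction).

Step 19
Reactants: 26 bis-Mannich base
Product: 28 vinyl ketone and α-methylene lactone (triene), via bis-trimethylammonium diiodide 27 (not isolated)
Conditions: MeI (excess), THF, rt; then aq. NaHCO3/CH2Cl2, rt; used at once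
Reagents that add atoms: none
Why: Exhaustive N-methylation followed by mild E1cB elimination of trimethylamine unveils both the C1 vinyl ketone and the C11=C13 methylene in one operation.

Step 20
Reactants: 28 vinyl ketone and α-methylene lactone (triene)
Product: 29 ring A enone (tricyclic 5,10-epoxy-1-oxo-2-ene; C8–OTES; C15–OTBDPS)
Conditions: second-generation Hoveyda–Grubbs catalyst (15 mol%), 1,4-benzoquinone (30 mol%), toluene (1 mM), 80 °C
Reagents that add atoms: none
Why: Ring-closing metathesis between the C4 vinyl group and the vinyl ketone closes ring A (O–C10–C1–C2=C3–C4–C5) with loss of ethene; it is chosen because it is irreversible, needs no base (C4–H is γ to the new enone and C5–O is open to elimination) and is a known way to close trans-intrabridgehead bicyclo[4.4.1]undecenes, while the 1,1-disubstituted electron-poor lactone methylene should not take part.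

Step 21
Reactants: 29 ring A enone
Product: 30 8β-alcohol of the tricycle (C15–OTBDPS retained)
Conditions: HF·pyridine, pyridine, THF, 0 °C
Reagents that add atoms: none
Why: Buffered HF·pyridine cleaves the secondary TES ether much faster than the primary TBDPS ether and keeps the medium non-basic.

Step 22
Reactants: 30 8β-alcohol of the tricycle; 31 angelic acid
Product: 33 C8 angelate (C15–OTBDPS), via angelic 2,4,6-trichlorobenzoic anhydride 32 (not isolated)
Conditions: 31, 2,4,6-trichlorobenzoyl chloride, Et3N, toluene, rt; then 30, toluene, 75 °C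
Reagents that add atoms: none
Why: Yamaguchi-type acylation through the mixed anhydride, run without DMAP, should transfer the angeloyl group to the hindered C8 hydroxyl without Z to E isomerisation to the tiglate.

Step 23
Reactants: 33 C8 angelate (C15–OTBDPS)
Product: 34 CNP0274187.1 (target; 4R,5R,6S,7R,8R,10S)
Conditions: HF·pyridine, THF, 0 °C → rt
Reagents that add atoms: none
Why: Acidic fluoride removal of the primary TBDPS ether frees the C15 hydroxyl under conditions the enone, the α-methylene lactone and the angelate should tolerate.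

**Compound list**

1 | (S)-5-(hydroxymethyl)furan-2(5H)-one | O=C1C=C[C@@H](CO)O1 | starting material
2 | (S)-5-{[(tert-butyldimethylsilyl)oxy]methyl}furan-2(5H)-one | O=C1C=C[C@@H](CO[Si](C)(C)C(C)(C)C)O1 | intermediate
3 | isopropenylmagnesium bromide | CC(=C)[Mg]Br | starting material
4 | (4R,5S)-5-{[(tert-butyldimethylsilyl)oxy]methyl}-4-(prop-1-en-2-yl)dihydrofuran-2(3H)-one | O=C1C[C@H](C(C)=C)[C@@H](CO[Si](C)(C)C(C)(C)C)O1 | intermediate
5 | secondary ozonide of 4 (3-methyl-1,2,4-trioxolan-3-yl on C7) | O=C1C[C@H](C2(C)OCOO2)[C@@H](CO[Si](C)(C)C(C)(C)C)O1 | intermediate (not isolated)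
6 | (4S,5S)-4-acetyl-5-{[(tert-butyldimethylsilyl)oxy]methyl}dihydrofuran-2(3H)-one | O=C1C[C@H](C(C)=O)[C@@H](CO[Si](C)(C)C(C)(C)C)O1 | intermediate
7 | (4S,5S)-4-acetyl-5-(hydroxymethyl)dihydrofuran-2(3H)-one | O=C1C[C@H](C(C)=O)[C@@H](CO)O1 | intermediate
8 | (2S,3S)-3-acetyl-5-oxotetrahydrofuran-2-carbaldehyde | O=C1C[C@H](C(C)=O)[C@@H](C=O)O1 | intermediate
9 | (Z)-but-2-ene-1,4-diol | OC/C=C\CO | starting material
10 | (Z)-4-[(tert-butyldiphenylsilyl)oxy]but-2-en-1-ol | OC/C=C\CO[Si](c1ccccc1)(c1ccccc1)C(C)(C)C | intermediate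
11 | (Z)-tert-butyl[(4-chlorobut-2-en-1-yl)oxy]diphenylsilane | ClC/C=C\CO[Si](c1ccccc1)(c1ccccc1)C(C)(C)C | intermediate
12 | (Z)-tert-butyldiphenyl{[4-(trichlorosilyl)but-2-en-1-yl]oxy}silane | Cl[Si](Cl)(Cl)C/C=C\CO[Si](c1ccccc1)(c1ccccc1)C(C)(C)C | intermediate (not isolated)
13 | (4S,5S)-4-acetyl-5-[(1R,2R)-2-{[(tert-butyldiphenylsilyl)oxy]methyl}-1-hydroxybut-3-en-1-yl]dihydrofuran-2(3H)-one | O=C1C[C@H](C(C)=O)[C@@H]([C@H](O)[C@H](C=C)CO[Si](c2ccccc2)(c2ccccc2)C(C)(C)C)O1 | intermediate
14 | 4-(trimethylsilyl)but-3-yn-2-one | CC(=O)C#C[Si](C)(C)C | starting material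
15 | (3,3-dimethoxybut-1-yn-1-yl)trimethylsilane | CC(OC)(OC)C#C[Si](C)(C)C | intermediate
16 | (3-methoxybut-3-en-1-yn-1-yl)trimethylsilane | C=C(OC)C#C[Si](C)(C)C | intermediate
17 | O5 mixed methyl ketal of 13 with 4-(trimethylsilyl)but-3-yn-2-one (4R,5R,6S,7S; ketal carbon both epimers) | O=C1C[C@H](C(C)=O)[C@@H]([C@H](OC(C)(OC)C#C[Si](C)(C)C)[C@H](C=C)CO[Si](c2ccccc2)(c2ccccc2)C(C)(C)C)O1 | intermediate
18 | C8 trimethylsilyl enol ether of 17 (key-step precursor) | O=C1C[C@H](C(=C)O[Si](C)(C)C)[C@@H]([C@H](OC(C)(OC)C#C[Si](C)(C)C)[C@H](C=C)CO[Si](c2ccccc2)(c2ccccc2)C(C)(C)C)O1 | intermediate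
19 | C10 oxocarbenium triflate from 18 | O=C1C[C@H](C(=C)O[Si](C)(C)C)[C@@H]([C@H]([O+]=C(C)C#C[Si](C)(C)C)[C@H](C=C)CO[Si](c2ccccc2)(c2ccccc2)C(C)(C)C)O1.[O-]S(=O)(=O)C(F)(F)F | intermediate (not isolated)
20 | ring B oxepan-4-one trans-fused to the 6,12-lactone; C10 methyl and (trimethylsilyl)ethynyl; C5 carrying CH(CH=CH2)(CH2OTBDPS) (4R,5R,6S,7S,10S) | O=C1C[C@@H]2C(=O)C[C@@](C)(C#C[Si](C)(C)C)O[C@H]([C@H](C=C)CO[Si](c3ccccc3)(c3ccccc3)C(C)(C)C)[C@H]2O1 | intermediate
21 | 8β-alcohol of 20 (4R,5R,6S,7R,8R,10S) | O=C1C[C@@H]2[C@H](O)C[C@@](C)(C#C[Si](C)(C)C)O[C@H]([C@H](C=C)CO[Si](c3ccccc3)(c3ccccc3)C(C)(C)C)[C@H]2O1 | intermediate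
22 | C8 triethylsilyl ether of 21 | O=C1C[C@@H]2[C@H](O[Si](CC)(CC)CC)C[C@@](C)(C#C[Si](C)(C)C)O[C@H]([C@H](C=C)CO[Si](c3ccccc3)(c3ccccc3)C(C)(C)C)[C@H]2O1 | intermediate
23 | 10-ethynyl compound (terminal alkyne) | O=C1C[C@@H]2[C@H](O[Si](CC)(CC)CC)C[C@@](C)(C#C)O[C@H]([C@H](C=C)CO[Si](c3ccccc3)(c3ccccc3)C(C)(C)C)[C@H]2O1 | intermediate
24 | 10-acetyl compound (C1 methyl ketone) | O=C1C[C@@H]2[C@H](O[Si](CC)(CC)CC)C[C@@](C)(C(C)=O)O[C@H]([C@H](C=C)CO[Si](c3ccccc3)(c3ccccc3)C(C)(C)C)[C@H]2O1 | intermediate
25 | dilithium bis-enolate of 24 (lactone C11 and ketone C2) | [Li]OC1=C[C@@H]2[C@H](O[Si](CC)(CC)CC)C[C@@](C)(C(=C)O[Li])O[C@H]([C@H](C=C)CO[Si](c3ccccc3)(c3ccccc3)C(C)(C)C)[C@H]2O1 | intermediate (not isolated)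
26 | bis-Mannich base (C11–CH2NMe2, C11 epimers; C1 ketone as 3-(dimethylamino)propanoyl) | O=C1C(CN(C)C)[C@@H]2[C@H](O[Si](CC)(CC)CC)C[C@@](C)(C(=O)CCN(C)C)O[C@H]([C@H](C=C)CO[Si](c3ccccc3)(c3ccccc3)C(C)(C)C)[C@H]2O1 | intermediate
27 | bis-trimethylammonium diiodide of 26 | O=C1C(C[N+](C)(C)C)[C@@H]2[C@H](O[Si](CC)(CC)CC)C[C@@](C)(C(=O)CC[N+](C)(C)C)O[C@H]([C@H](C=C)CO[Si](c3ccccc3)(c3ccccc3)C(C)(C)C)[C@H]2O1.[I-].[I-] | intermediate (not isolated)
28 | triene: 10-acryloyl (C1 vinyl ketone), C11=C13 methylene lactone, C4 vinyl | O=C1C(=C)[C@@H]2[C@H](O[Si](CC)(CC)CC)C[C@@](C)(C(=O)C=C)O[C@H]([C@H](C=C)CO[Si](c3ccccc3)(c3ccccc3)C(C)(C)C)[C@H]2O1 | intermediate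
29 | ring A enone: 8-O-TES, 15-O-TBDPS derivative of the deacylated target | C=C1C(=O)O[C@@H]2[C@@H]3O[C@@](C)(C[C@@H](O[Si](CC)(CC)CC)[C@@H]12)C(=O)C=C[C@@H]3CO[Si](c4ccccc4)(c4ccccc4)C(C)(C)C | intermediate
30 | 8β-alcohol, 15-O-TBDPS | C=C1C(=O)O[C@@H]2[C@@H]3O[C@@](C)(C[C@@H](O)[C@@H]12)C(=O)C=C[C@@H]3CO[Si](c4ccccc4)(c4ccccc4)C(C)(C)C | intermediate
31 | angelic acid, (Z)-2-methylbut-2-enoic acid | C/C=C(/C)C(=O)O | starting material
32 | angelic 2,4,6-trichlorobenzoic anhydride | C/C=C(/C)C(=O)OC(=O)c1c(Cl)cc(Cl)cc1Cl | intermediate (not isolated)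
33 | 8-O-angeloyl, 15-O-TBDPS compound | C=C1C(=O)O[C@@H]2[C@@H]3O[C@@](C)(C[C@@H](OC(=O)/C(C)=C\C)[C@@H]12)C(=O)C=C[C@@H]3CO[Si](c4ccccc4)(c4ccccc4)C(C)(C)C | intermediate
34 | CNP0274187.1 (4R,5R,6S,7R,8R,10S) | C=C1C(=O)O[C@@H]2[C@@H]3O[C@@](C)(C[C@@H](OC(=O)/C(C)=C\C)[C@@H]12)C(=O)C=C[C@@H]3CO | target

**Step count**

Total: 23 steps. Longest linear sequence: 19 steps (1 → 34 through steps 1–5, 8, 11–23).

**Steps most likely to fail**

1. Step 13 (key step). The mixed ketal may ionise at the C10–O5 bond instead of C10–OMe and fragment back to the C5 alcohol. The oxocarbenium ion may lose a proton to the enol ether, the enol silane may be cleaved before it attacks, or attack may come from the other face and give the C10 epimer. The fallback makes the C9–C10 and C10–O5 bonds in two known operations; it sets out from 13 and 14 and comes back at 20. Ketone 13 would be treated with LiN(i-Pr)2 (2.2 equiv, THF, −78 °C) to form the C5 alkoxide and the kinetic C9 enolate, which should add 1,2 to ynone 14 to give the aldol adduct, the C10 tertiary propargylic carbinol F1 (both C10 epimers). Camphorsulfonic acid in CH2Cl2 at 40 °C should then dehydrate the tertiary carbinol to the C9=C10 enone and allow reversible intramolecular oxa-Michael addition of the C5 hydroxyl (the aldol/dehydrative cycloetherification sequence known for tetrahydropyran-4-ones). Under thermodynamic control this is expected to settle on the epimer with the methyl group pseudo-equatorial and the slim alkyne pseudo-axial, that is 20.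

2. Step 20. Closure of the strained trans-bridged ring A may be slower than intermolecular cross-metathesis, so that dimers form, or the ruthenium carbene may be diverted to the lactone methylene; the electron-poor, hindered vinyl ketone may also react sluggishly. The fallback closes the ring at the carbinol oxidation level; it sets out from 28 and comes back at 29. Luche reduction of 28 (NaBH4, CeCl3·7H2O, MeOH, −78 °C, where the ketone should be reduced before the methylene lactone) would give the C1 allylic alcohol F2 (both C1 epimers), in which C1 is sp3 and both reacting olefins are unactivated. Ring-closing metathesis with the same catalyst should give the cyclic allylic alcohol F3, and Dess–Martin oxidation of the C1 carbinol returns enone 29.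

3. Step 8. The Z geometry may erode while the allyltrichlorosilane is formed, which would give the 4,5-anti isomer, or Felkin facial selectivity at the α-acyloxy aldehyde may be poor; the aldehyde may also epimerise at C6 before it is consumed. The fallback changes from a closed to an open transition state, in which syn selectivity does not depend on olefin geometry; it sets out from 11 and 8 and comes back at 13. Chloride 11 would be treated with Bu3SnLi (THF, −78 °C) to give the allylstannane F4, and BF3·OEt2-promoted addition of F4 to aldehyde 8 (CH2Cl2, −78 °C, antiperiplanar open transition state, Felkin attack under non-chelating Lewis acid) should give the 4,5-syn-5,6-anti alcohol 13.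

**Further compounds**

F1 | step 13 | aldol adduct of the C9 enolate of 13 with ynone 14 (C10 tertiary propargylic carbinol, both C10 epimers) | O=C1C[C@H](C(=O)CC(C)(O)C#C[Si](C)(C)C)[C@@H]([C@H](O)[C@H](C=C)CO[Si](c2ccccc2)(c2ccccc2)C(C)(C)C)O1
F2 | step 20 | C1 allylic alcohol from 28 (both C1 epimers) | O=C1C(=C)[C@@H]2[C@H](O[Si](CC)(CC)CC)C[C@@](C)(C(O)C=C)O[C@H]([C@H](C=C)CO[Si](c3ccccc3)(c3ccccc3)C(C)(C)C)[C@H]2O1
F3 | step 20 | ring A cyclic allylic alcohol (C1 carbinol, both epimers) | C=C1C(=O)O[C@@H]2[C@@H]3O[C@@](C)(C[C@@H](O[Si](CC)(CC)CC)[C@@H]12)C(O)C=C[C@@H]3CO[Si](c4ccccc4)(c4ccccc4)C(C)(C)C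
F4 | step 8 | (Z)-tert-butyldiphenyl{[4-(tributylstannyl)but-2-en-1-yl]oxy}silane | CCCC[Sn](CCCC)(CCCC)C/C=C\CO[Si](c1ccccc1)(c1ccccc1)C(C)(C)C
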